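The plan cuts the two bonds that tie the side chains to the oxolane ring: C4–carbinol carbon and C3–benzylic CH2. Ring carbons C3 and C4 are neighbours, each bears a single carbon substituent, and the two substituents lie on opposite faces. That is the footprint of Michael addition followed by enolate alkylation on a butenolide, whose carbonyl (C2) and acetal (C5) carbons later become the ring OCH2 groups. In one flask a lithiated O-benzylsyringaldehyde dithiane (masked aroyl anion) adds to enantiopure (5R)-menthyloxybutenolide and the enolate is trapped by O-benzylvanillyl bromide. This forges both bonds and both ring stereocentres under control of the acetal centre. The carbinol centre is set late by a matched ketone reduction.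

Key step: step 8

Remark on the chemistry: the ring numbering O1, C2, C3 (guaiacylmethyl-bearing), C4 (carbinol-bearing), C5 is kept from lactone to target. CIP analysis of the target SMILES gives 3R, 4R and S at the carbinol carbon. In the systematic names of 20–22 the oxolan-3-yl locant falls on the carbinol-bearing carbon, and both ring centres are R either way. The (5R)-butenolide from natural (−)-menthol leads to this enantiomeric series.

Step 1
Reactants: 1 furfural
Product: 3 5-hydroxyfuran-2(5H)-one, via furfural endoperoxide 2 (not isolated)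
Conditions: O2, hν (visible), rose bengal disodium salt C20H2Cl4I4Na2O5 (cat.), MeOH, 15–20 °C
Reagents that add atoms: dioxygen, O=O
Why: Dye-sensitised singlet-oxygen [4+2] cycloaddition across C2/C5 of the furan gives endoperoxide 2, whose formyl group is attacked by methanol and expelled as the formate ester while the O–O bond breaks, a well-established photo-oxygenation route to the γ-hydroxybutenolide (the hemiacetal carbon is configurationally labile, so no stereocentre is fixed).

Step 2
Reactants: 3 5-hydroxyfuran-2(5H)-one; 4 (1R,2S,5R)-menthol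
Product: 6 (5R)-5-[(1R,2S,5R)-menthyloxy]furan-2(5H)-one, via (5S)-acetal epimer 5 (not isolated)
Conditions: (1S)-camphor-10-sulfonic acid (cat.), PhMe, reflux, Dean–Stark; crystallisation from hexane, mother liquor re-equilibrated with the acid and recrystallised
Reagents that add atoms: none
Why: Acid-catalysed acetalisation of the pseudo-acid with azeotropic water removal gives both C5 epimers, which interconvert through the ring oxocarbenium ion, and because the (5R)-isomer is the one that crystallises, C5 is set by crystallisation-driven epimerisation while the three menthyl centres come unchanged from the chiral pool.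

Step 3
Reactants: 7 syringaldehyde
Product: 8 4-(benzyloxy)-3,5-dimethoxybenzaldehyde
Conditions: BnBr, K2CO3, DMF, 60 °C
Reagents that add atoms: benzyl bromide, BrCc1ccccc1
Why: Williamson ether synthesis of an acidic phenoxide with a reactive benzylic halide, in which warming in DMF offsets the flanking by two methoxy groups and the aldehyde is inert to carbonate.

Step 4
Reactants: 8 4-(benzyloxy)-3,5-dimethoxybenzaldehyde
Product: 9 2-[4-(benzyloxy)-3,5-dimethoxyphenyl]-1,3-dithiane
Conditions: HS(CH2)3SH, BF3·OEt2 (cat.), CH2Cl2, 0 °C → rt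
Reagents that add atoms: propane-1,3-dithiol, SCCCS
Why: Lewis-acid-catalysed thioacetalisation of an aromatic aldehyde, in which a catalytic charge of BF3·OEt2 at low temperature leaves the aryl benzyl ether untouched.

Step 5
Reactants: 10 vanillin
Product: 11 4-(benzyloxy)-3-methoxybenzaldehyde
Conditions: BnBr, K2CO3, DMF, 50 °C
Reagents that add atoms: benzyl bromide, BrCc1ccccc1
Why: Williamson ether synthesis on the only acidic site of the molecule.

Step 6
Reactants: 11 4-(benzyloxy)-3-methoxybenzaldehyde
Product: 12 [4-(benzyloxy)-3-methoxyphenyl]methanol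
Conditions: NaBH4, MeOH/THF, 0 °C
Reagents that add atoms: none
Why: Borohydride reduction of an aromatic aldehyde to the benzylic alcohol, to which both ether groups are inert.

Step 7
Reactants: 12 [4-(benzyloxy)-3-methoxyphenyl]methanol
Product: 13 4-(benzyloxy)-3-methoxybenzyl bromide
Conditions: PBr3, Et2O, 0 °C; used without storage
Reagents that add atoms: phosphorus tribromide, BrP(Br)Br
Why: Bromodehydroxylation through the phosphite ester and displacement by bromide, run cold and followed by immediate use so that the electron-rich benzylic bromide has no time to self-alkylate.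

Step 8
Reactants: 9 2-[4-(benzyloxy)-3,5-dimethoxyphenyl]-1,3-dithiane; 6 (5R)-5-[(1R,2S,5R)-menthyloxy]furan-2(5H)-one; 13 4-(benzyloxy)-3-methoxybenzyl bromide
Product: 16 (3R,4R,5R)-3-[4-(benzyloxy)-3-methoxybenzyl]-4-{2-[4-(benzyloxy)-3,5-dimethoxyphenyl]-1,3-dithian-2-yl}-5-[(1R,2S,5R)-menthyloxy]dihydrofuran-2(3H)-one, via 2-lithiodithiane 14 (not isolated), via lithium enolate 15 (not isolated)
Conditions: 9, n-BuLi, THF, −78 → −20 °C; 6, THF, −78 °C; 13, DMPU, −78 → −20 °C; aq NH4Cl
Reagents that add atoms: none
Why: n-BuLi removes the C2–H of 9 to give the sulfur-stabilised carbanion 14, which attacks the β-carbon of 6 in a Michael addition, and the resulting lithium enolate 15 is C-benzylated by SN2 attack on 13 once DMPU has broken up its aggregates. The closest known reaction type is the tandem conjugate addition/enolate alkylation of lithiated aryl dithioacetals on 2(5H)-furanones, the standard entry to dibenzylbutyrolactone lignans. No ring is closed, the lactone ring of 6 simply being carried on as the future oxolane. C4 is controlled by the C5 acetal centre, whose menthyloxy group blocks one face so that 14 enters anti to it, and C3 is controlled by the new bulky dithianyl group on C4, which sends the bromide to the opposite face, giving the all-trans (3R,4R,5R) array. The step needs 1,4- rather than 1,2-addition, secured by the soft, delocalised and bulky 2-aryl dithiane anion whose carbonyl addition is reversible at −78 °C, and it needs a single C-alkylation, secured by the crowding around C3 of 16, which blocks renewed enolisation.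

Step 9
Reactants: 16 the lactone acetal from step 8
Product: 17 (2R,3R)-2-[4-(benzyloxy)-3-methoxybenzyl]-3-{2-[4-(benzyloxy)-3,5-dimethoxyphenyl]-1,3-dithian-2-yl}butane-1,4-diol
Conditions: LiAlH4, THF, 0 °C → rt; H2O/aq NaOH work-up
Reagents that add atoms: none
Why: Exhaustive hydride reduction in which the lactone carbonyl is reduced and ring-opened, the freed C5 hemiacetal alkoxide expels menthoxide to give an aldehyde that is reduced in turn, so that both ring termini end as CH2OH, the auxiliary is released for recovery, and C3 and C4 stay intact because the transient aldehydes are reduced faster than they can enolise.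

Step 10
Reactants: 17 the (2R,3R)-1,4-diol
Product: 19 (3R,4R)-3-[4-(benzyloxy)-3-methoxybenzyl]-4-{2-[4-(benzyloxy)-3,5-dimethoxyphenyl]-1,3-dithian-2-yl}oxolane, via primary monotosylate 18 (not isolated)
Conditions: NaH (2.2 equiv), THF, 0 °C; TsCl (1.05 equiv), 0 °C → rt
Reagents that add atoms: none
Why: One-pot Williamson-type cyclodehydration in which the bis-alkoxide is sulfonylated once (preferentially at the hydroxymethyl group remote from the quaternary dithiane carbon) and the remaining alkoxide closes the oxolane by 5-exo-tet SN2 displacement at a primary carbon, faster than a second tosylation or attack by the weakly nucleophilic dithiane sulfur, with no stereocentre involved and the same ring formed whichever hydroxyl is activated.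

Step 11
Reactants: 19 the oxolane dithiane
Product: 20 [4-(benzyloxy)-3,5-dimethoxyphenyl]{(3R,4R)-4-[4-(benzyloxy)-3-methoxybenzyl]oxolan-3-yl}methanone
Conditions: MeI (excess), CaCO3, MeCN/H2O (4:1), 45 °C
Reagents that add atoms: water, O
Why: Alkylative dithiane hydrolysis in which S-methylation makes sulfur a leaving group and the aryl-stabilised thionium ion is captured by water, the non-oxidising carbonate-buffered medium sparing the electron-rich arenes and benzyl ethers, while C4 (now α to the ketone) is safe because the trans-3,4 arrangement is also the thermodynamic one.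

Step 12
Reactants: 20 the aryl oxolanyl ketone
Product: 21 (S)-[4-(benzyloxy)-3,5-dimethoxyphenyl]{(3R,4R)-4-[4-(benzyloxy)-3-methoxybenzyl]oxolan-3-yl}methanol
Conditions: (R)-Me-CBS oxazaborolidine C18H20BNO (20 mol %), BH3·SMe2, THF, −20 °C; MeOH quench
Reagents that add atoms: none
Why: Corey–Bakshi–Shibata reduction in which the (R)-oxazaborolidine binds the ketone with the aryl group as the large substituent and delivers hydride to the Re face to give the (S)-carbinol (the sense normal for aryl alkyl ketones), and the Felkin–Anh preference for attack anti to the more branched C3 arm of the α-stereocentre points to the same face, so reagent and substrate control should be matched.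

Step 13
Reactants: 21 the dibenzyl-protected (S)-carbinol
Product: 22 (S)-(4-hydroxy-3,5-dimethoxyphenyl)[(3R,4R)-4-(4-hydroxy-3-methoxybenzyl)oxolan-3-yl]methanol (target CNP0307127.1)
Conditions: H2 (1 atm), 10% Pd/C, EtOAc, rt, stopped after uptake of 2 equiv H2
Reagents that add atoms: none
Why: Catalytic hydrogenolysis of the two aryl benzyl ethers, which are cleaved much faster than a secondary benzylic alcohol in a neutral solvent at atmospheric pressure, so that stopping at two equivalents of hydrogen should leave the carbinol C–O bond and all three stereocentres intact.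

Compound list
1 | furfural (furan-2-carbaldehyde) | O=Cc1ccco1 | starting material
2 | furfural endoperoxide, 2,3,7-trioxabicyclo[2.2.1]hept-5-ene-1-carbaldehyde (racemic, formed in the flask) | O=CC12C=CC(OO1)O2 | intermediate
3 | 5-hydroxyfuran-2(5H)-one (labile hemiacetal) | O=C1C=CC(O)O1 | intermediate
4 | (1R,2S,5R)-menthol | C[C@@H]1CC[C@H]([C@@H](C1)O)C(C)C | starting material
5 | (5S)-5-[(1R,2S,5R)-menthyloxy]furan-2(5H)-one (epimer, equilibrated in the flask) | O=C1C=C[C@@H](O[C@@H]2C[C@H](C)CC[C@H]2C(C)C)O1 | intermediate
6 | (5R)-5-[(1R,2S,5R)-menthyloxy]furan-2(5H)-one | O=C1C=C[C@H](O[C@@H]2C[C@H](C)CC[C@H]2C(C)C)O1 | intermediate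
7 | syringaldehyde | COc1cc(C=O)cc(OC)c1O | starting material
8 | 4-(benzyloxy)-3,5-dimethoxybenzaldehyde | COc1cc(C=O)cc(OC)c1OCc1ccccc1 | intermediate
9 | 2-[4-(benzyloxy)-3,5-dimethoxyphenyl]-1,3-dithiane | COc1cc(C2SCCCS2)cc(OC)c1OCc1ccccc1 | intermediate
10 | vanillin | COc1cc(C=O)ccc1O | starting material
11 | 4-(benzyloxy)-3-methoxybenzaldehyde | COc1cc(C=O)ccc1OCc1ccccc1 | intermediate
12 | [4-(benzyloxy)-3-methoxyphenyl]methanol | COc1cc(CO)ccc1OCc1ccccc1 | intermediate
13 | 4-(benzyloxy)-3-methoxybenzyl bromide | COc1cc(CBr)ccc1OCc1ccccc1 | intermediate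
14 | 2-lithio-2-[4-(benzyloxy)-3,5-dimethoxyphenyl]-1,3-dithiane (formed in the flask) | [Li]C1(SCCCS1)c1cc(OC)c(OCc2ccccc2)c(OC)c1 | intermediate
15 | lithium enolate of the (4R,5R)-4-dithianyl-5-menthyloxy lactone (formed in the flask) | [Li]OC1=C[C@@H](C2(SCCCS2)c2cc(OC)c(OCc3ccccc3)c(OC)c2)[C@H](O[C@@H]2C[C@H](C)CC[C@H]2C(C)C)O1 | intermediate
16 | (3R,4R,5R)-3-[4-(benzyloxy)-3-methoxybenzyl]-4-{2-[4-(benzyloxy)-3,5-dimethoxyphenyl]-1,3-dithian-2-yl}-5-[(1R,2S,5R)-menthyloxy]dihydrofuran-2(3H)-one | COc1cc(C[C@H]2C(=O)O[C@@H](O[C@@H]3C[C@H](C)CC[C@H]3C(C)C)[C@@H]2C4(SCCCS4)c4cc(OC)c(OCc5ccccc5)c(OC)c4)ccc1OCc1ccccc1 | intermediate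
17 | (2R,3R)-2-[4-(benzyloxy)-3-methoxybenzyl]-3-{2-[4-(benzyloxy)-3,5-dimethoxyphenyl]-1,3-dithian-2-yl}butane-1,4-diol | COc1cc(C[C@@H](CO)[C@H](CO)C2(SCCCS2)c2cc(OC)c(OCc3ccccc3)c(OC)c2)ccc1OCc1ccccc1 | intermediate
18 | (2R,3R)-2-[4-(benzyloxy)-3-methoxybenzyl]-3-{2-[4-(benzyloxy)-3,5-dimethoxyphenyl]-1,3-dithian-2-yl}-4-hydroxybutyl 4-methylbenzenesulfonate (formed in the flask) | COc1cc(C[C@@H](COS(=O)(=O)c2ccc(C)cc2)[C@H](CO)C2(SCCCS2)c2cc(OC)c(OCc3ccccc3)c(OC)c2)ccc1OCc1ccccc1 | intermediate
19 | (3R,4R)-3-[4-(benzyloxy)-3-methoxybenzyl]-4-{2-[4-(benzyloxy)-3,5-dimethoxyphenyl]-1,3-dithian-2-yl}oxolane | COc1cc(C[C@H]2COC[C@@H]2C3(SCCCS3)c3cc(OC)c(OCc4ccccc4)c(OC)c3)ccc1OCc1ccccc1 | intermediate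
20 | [4-(benzyloxy)-3,5-dimethoxyphenyl]{(3R,4R)-4-[4-(benzyloxy)-3-methoxybenzyl]oxolan-3-yl}methanone | COc1cc(C[C@H]2COC[C@@H]2C(=O)c2cc(OC)c(OCc3ccccc3)c(OC)c2)ccc1OCc1ccccc1 | intermediate
21 | (S)-[4-(benzyloxy)-3,5-dimethoxyphenyl]{(3R,4R)-4-[4-(benzyloxy)-3-methoxybenzyl]oxolan-3-yl}methanol | COc1cc(C[C@H]2COC[C@@H]2[C@H](O)c2cc(OC)c(OCc3ccccc3)c(OC)c2)ccc1OCc1ccccc1 | intermediate
22 | (S)-(4-hydroxy-3,5-dimethoxyphenyl)[(3R,4R)-4-(4-hydroxy-3-methoxybenzyl)oxolan-3-yl]methanol | COc1cc(C[C@H]2COC[C@@H]2[C@H](O)c2cc(OC)c(O)c(OC)c2)ccc1O | target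

Total step count: 13.
Longest linear sequence: 9 steps (10 → 11 → 12 → 13 → 16 → 17 → 19 → 20 → 21 → 22).

Steps most likely to fail

Risk 1 (step 8). The Michael addition may be eroded by attack at the lactone carbonyl or by deprotonation of the acidic acetal C5–H of 6. The hindered enolate may also be captured so slowly that it is merely protonated on work-up. Fallback: the two bond formations are uncoupled. Setting out from 9 and 6, the conjugate addition is run alone (through 14) and quenched with aq NH4Cl. This gives (4R,5R)-4-{2-[4-(benzyloxy)-3,5-dimethoxyphenyl]-1,3-dithian-2-yl}-5-[(1R,2S,5R)-menthyloxy]dihydrofuran-2(3H)-one F1, which is purified. It is then re-enolised with LiN(SiMe3)2 in THF/DMPU at −78 °C (enolate 15 again) and alkylated with 13 under conditions tuned for this bond alone. The dithianyl group again directs attack to the opposite face, and the route is rejoined at 16.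

Risk 2 (step 12). Facial selectivity may be poor, because the smaller ketone substituent is itself a branched ring carbon and the catalyst may differentiate it only weakly from the aryl group. Fallback: selectivity is given up and the wrong centre is corrected by inversion. Setting out from 20, plain NaBH4 reduction in MeOH gives 21 together with its carbinol epimer (R)-[4-(benzyloxy)-3,5-dimethoxyphenyl]{(3R,4R)-4-[4-(benzyloxy)-3-methoxybenzyl]oxolan-3-yl}methanol F2. The two are separated by chromatography. The epimer is inverted in a Mitsunobu reaction (PPh3, DIAD, 4-nitrobenzoic acid, THF, 0 °C) to (S)-[4-(benzyloxy)-3,5-dimethoxyphenyl]{(3R,4R)-4-[4-(benzyloxy)-3-methoxybenzyl]oxolan-3-yl}methyl 4-nitrobenzoate F3. Methanolysis with K2CO3 in MeOH rejoins the route at 21. The para oxygen of this aryl ring is twisted out of conjugation by its two ortho methoxy groups, which should hold back ionisation and keep the displacement SN2.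

Risk 3 (step 13). Hydrogenolysis may run on past the benzyl ethers and strip the electron-rich benzylic hydroxyl group. Acidic sites on the catalyst may also epimerise the carbinol through a quinone-methide pathway once the para phenol is free. Fallback: the phenol protecting groups are exchanged before the carbinol exists, so the benzylic alcohol never meets hydrogen and palladium.
- Setting out from 20, H2 and 10% Pd/C in EtOAc give (4-hydroxy-3,5-dimethoxyphenyl)[(3R,4R)-4-(4-hydroxy-3-methoxybenzyl)oxolan-3-yl]methanone F4.
- TBSCl and imidazole in DMF give its bis(tert-butyldimethylsilyl) ether F5.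
- The reduction of step 12 gives the bis-silylated (S)-carbinol F6.
- Bu4NF buffered with AcOH in THF at 0 °C frees both phenols and rejoins the route at 22.

Further compounds
F1 | step 8 | (4R,5R)-4-{2-[4-(benzyloxy)-3,5-dimethoxyphenyl]-1,3-dithian-2-yl}-5-[(1R,2S,5R)-menthyloxy]dihydrofuran-2(3H)-one | O=C1C[C@@H](C2(SCCCS2)c2cc(OC)c(OCc3ccccc3)c(OC)c2)[C@H](O[C@@H]2C[C@H](C)CC[C@H]2C(C)C)O1
F2 | step 12 | (R)-[4-(benzyloxy)-3,5-dimethoxyphenyl]{(3R,4R)-4-[4-(benzyloxy)-3-methoxybenzyl]oxolan-3-yl}methanol | COc1cc(C[C@H]2COC[C@@H]2[C@@H](O)c2cc(OC)c(OCc3ccccc3)c(OC)c2)ccc1OCc1ccccc1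
F3 | step 12 | (S)-[4-(benzyloxy)-3,5-dimethoxyphenyl]{(3R,4R)-4-[4-(benzyloxy)-3-methoxybenzyl]oxolan-3-yl}methyl 4-nitrobenzoate | COc1cc(C[C@H]2COC[C@@H]2[C@H](OC(=O)c2ccc(cc2)[N+](=O)[O-])c2cc(OC)c(OCc3ccccc3)c(OC)c2)ccc1OCc1ccccc1
F4 | step 13 | (4-hydroxy-3,5-dimethoxyphenyl)[(3R,4R)-4-(4-hydroxy-3-methoxybenzyl)oxolan-3-yl]methanone | COc1cc(C[C@H]2COC[C@@H]2C(=O)c2cc(OC)c(O)c(OC)c2)ccc1O
F5 | step 13 | bis(tert-butyldimethylsilyl) ether of F4 | COc1cc(C[C@H]2COC[C@@H]2C(=O)c2cc(OC)c(O[Si](C)(C)C(C)(C)C)c(OC)c2)ccc1O[Si](C)(C)C(C)(C)C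
F6 | step 13 | bis(tert-butyldimethylsilyl) ether of the (S)-carbinol 22 | COc1cc(C[C@H]2COC[C@@H]2[C@H](O)c2cc(OC)c(O[Si](C)(C)C(C)(C)C)c(OC)c2)ccc1O[Si](C)(C)C(C)(C)C
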